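(Readings and results stem from a simulated flask with made-up constants, noise included.)

This flask cannot turn more than 70.0% of its solid substrate charge into target, because each target takes one coupling partner and less partner than solid substrate is charged. So coupling partner is the limiting reagent here, and what counts is how much of it reaches target.

| flask | solid substrate | coupling partner | remark | time |
|---|---|---|---|---|
| north | 0.030 M | 0.0427 M | run made earlier |  |
| north-west | 0.046 M | 0.0427 M | run made earlier |  |
| flask | 0.061 M | 0.0427 M |  | 80 min |

| run | time / min | target / % | dissolved substrate / % | solid substrate / % |
|---|---|---|---|---|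
| north | 6.00 | 91 | 8 | 0 |
| north | 10.0 | 97 | 6 | 1 |
| north | 20.0 | 99 | 0 | 0 |
| north | 30.0 | 98 | 0 | 1 |
| north | 50.0 | 100 | 0 | 0 |
| north | 80.0 | 100 | 1 | 0 |
| north-west | 5.00 | 65 | 29 | 7 |
| north-west | 15.0 | 86 | 15 | 0 |
| north-west | 30.0 | 88 | 17 | 0 |
| north-west | 40.0 | 88 | 13 | 0 |
| north-west | 60.0 | 88 | 15 | 0 |
| north-west | 80.0 | 87 | 12 | 0 |

(scatter of a reading: 1.5 percentage points)

- the target standing at 80 min, as a percentage of the solid substrate charged
- concentration of dissolved substrate in solution at 80 min, in percent of saturation

The north run reaches 100%, but the north-west run stands still near 87.8% with dissolved substrate still at 12%. We read that as partner spent. Target there reads as 94.5% of the partner charge, and this is the delivered share: the part of the coupling partner's charge that ends up as target. We freeze it for the flask, which has the same partner charge and more solid substrate.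

Our curve for the flask starts as north-west did, whose target at 5.00 min equals 49.0% of the flask's charge. It bends by about 15.0 min, where north-west already reads 86%, and then lies flat at 66.2%. That leaves 33.8% of the charge unconverted. At 5.00 min north-west read solid beside dissolved substrate equal to 21.9% of this charge, so we take saturation to lie near or above that reading, and we expect solid left and 100% saturation in the flask, though the readings don't prove it.

The forecast gives 67% against our 66.2%, and 100%, saying: "In the flask the partner is clearly limiting".

The flask gives 65.9% and 100%, with coupling partner at 0% of its own charge and, as parts of the solid charged, solid substrate at 11.2% beside dissolved substrate at 23.0%.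

    solid substrate ⇌ dissolved substrate, rate k1*(cs1 - [dissolved substrate]) while solid is left; crystals form when [dissolved substrate] > cs1 (solubility = 14.0 mM, k = 0.0441 s⁻¹)
    dissolved substrate + coupling partner → target (k = 0.414 L mol⁻¹ s⁻¹)
    coupling partner → decomposed reagent (k = 2.76 × 10⁻⁴ s⁻¹)

At 2.12 min in the flask the coupling step uses partner 17 times as fast as decomposition does, and the flask's delivered share comes to 94.1%. Carried to a neighbour flask, like this one but charged with 0.10 M of solid substrate, our share gives 40.4%, and that neighbour stands at 40.2%.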